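Each starting complex that reacts takes one incoming ligand, and each complex with one exchanged that reacts further takes another, so the ligand charged is shared out along the chain.

| flask | starting complex | incoming ligand | remark | time |
|---|---|---|---|---|
| north-west | 1 M | 0.58 equiv | run made earlier |  |
| north-east | 1 M | 1.2 equiv | run made earlier |  |
| alpha | 1.0 M | 0.500 equiv |  | 12 min |
| gamma | 1.0 M | 0.750 equiv |  | 12 min |
| zeta | 1.0 M | 1.10 equiv |  | 12 min |

| run | time / min | starting complex / % | complex with one exchanged / % | over-reaction product / % | complex with two exchanged / % |
|---|---|---|---|---|---|
| north-west | 2.00 | 55.4 | 41.7 | 0.4 | 2.7 |
| north-west | 4.00 | 49.4 | 46.9 | 0.1 | 4.3 |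
| north-west | 6.00 | 47.5 | 48.1 | 0.4 | 3.9 |
| north-west | 8.00 | 47.0 | 48.2 | 0.2 | 4.9 |
| north-east | 0.667 | 51.0 | 45.4 | 0.3 | 3.6 |
| north-east | 1.50 | 30.9 | 58.3 | 0.9 | 8.8 |
| north-east | 4.00 | 15.8 | 65.0 | 2.8 | 16.3 |
| north-east | 8.00 | 12.2 | 64.6 | 3.7 | 19.7 |

(standard deviation of a reading: 0.3 percentage points)

- which of these there is most of at the end, counted by the starting complex in it, alpha (over-reaction product / complex with one exchanged / starting complex / complex with two exchanged)
- which of these there is most of at the end, counted by the starting complex in it, gamma (over-reaction product / complex with one exchanged / starting complex / complex with two exchanged)
- which of these there is most of at the end, counted by the starting complex in it, zeta (over-reaction product / complex with one exchanged / starting complex / complex with two exchanged)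
- amount of the one of these that there is most of at the end, in percent of the starting complex charged, alpha
- amount of the one of these that there is most of at the end, in percent of the starting complex charged, gamma
- amount of the one of these that there is most of at the end, in percent of the starting complex charged, zeta

North-west and alpha look nearly the same, with 0.58 equiv and 0.500 equiv of incoming ligand. North-west's starting complex moves 0.5 percentage points between its last two readings. Counted as one, two and three ligands per product, north-west's products at its last reading have taken ligand equal to 58.6% of the complex charged, which matches the 0.58 equiv charged within scatter. The ligand is therefore the limiting reagent there, and that run's starting complex reads 47.0% at 8.00 min. Alpha has 0.0800 less ligand per complex charged, so its starting complex should stop higher, and the question is what a point of starting complex costs in ligand.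

Both steps use the same ligand, so it cancels from their ratio. The complex with one exchanged is consumed s times B/A as fast as the starting complex, where B and A are their amounts and s is the second-exchange ratio (selectivity factor), k2/k1. On such a pair of steps the top of the B curve lies where B = A^s, so s = ln B / ln A there. North-east's last two readings lie near that top, and the mean of the two ratios reads 0.221.

The ligand cost per starting complex is then about one plus s times B/A, which is 1.23 at north-west's last reading. By this reckoning alpha's missing ligand leaves the starting complex higher by 6.52% of the complex charged, giving 53.5%. The complex with one exchanged comes to 43.2%, behind the starting complex. Alpha's 12 min exceeds north-west's last reading at 8.00 min.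

The forecast gives starting complex at 53.5% for alpha, complex with one exchanged at 57.5% for gamma and complex with one exchanged at 65% for zeta, on the ground that “Reaction stops when the ligand runs out”.

Alpha ends with starting complex at 53.6%, gamma with complex with one exchanged at 57.1%, and zeta with complex with one exchanged at 64.8%.

    starting complex + incoming ligand → leaving ligand + complex with one exchanged (k = 0.0190 L mol⁻¹ s⁻¹)
    complex with one exchanged + incoming ligand → leaving ligand + complex with two exchanged (k = 0.00430 L mol⁻¹ s⁻¹)
    complex with two exchanged + incoming ligand → leaving ligand + complex with three exchanged (k = 6.60 × 10⁻⁴ L mol⁻¹ s⁻¹)
    complex with two exchanged + incoming ligand → over-reaction product (k = 0.00410 L mol⁻¹ s⁻¹)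

In alpha, 0.010% of the charged ligand is free at 12.0 min, against 54% of the starting complex. Gamma read at 3.0 min holds 40.1% starting complex, 53.3% complex with one exchanged, and 11% of its ligand free, which is 0.0791 per complex charged. With s, the cost at that reading is 1.29, so that ligand reckons to remove about 6.1 points of starting complex, and gamma's starting complex ends at 34.4%.

(All runs were generated by integration with constants of no real substance, noise included.)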